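**Plan**

1. Locants: ring carbons C1 (C–OH carrying the butenoyl chain C2–C4, C15), C5 (CH–O-isobutyryl), C6 (lactone O–CH), C7 (ring-fusion CH), C8 (CH2), C9 (CHOH), C10 (CHCH3); lactone C11 (α-C), C12 (C=O), C13 (=CH2); β = ring face of the C1–OH, α = the other face.
2. Retrosynthesis, in order: cut C2–C3 (propenyl onto a C2 aldehyde), C11=C13, the C5 ester, C10–CH3 and C7–C11; re-bond the C1 oxygen to C8 as an ether bridge with C9 as a ketone; then cut C7–C8 and C5–C1 together.
3. That double cut is a (4+3) cycloaddition of a 2-substituted furan (C8–C9–C10–C1 plus the C1 oxygen) with a 1-alkoxy-2-silyloxyallyl cation (C7–C6–C5). It is possible because the tertiary O on C1 lies 1,4 to the C8 methylene across the seven-membered ring, with the oxygenated C9 next to C8: the furan oxygen can serve as a temporary C1–O–C8 bridge and be released by SmI2 once C9 is a ketone.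
4. Forward: the cycloaddition makes the cycloheptane and the bridge (an 8-oxabicyclo[3.2.1]octenone) first; the lactone is fused at C6/C7; C9 is oxidised and C10 methylated on the two-carbon bridge; ester, methylene and C3–C15 follow; the bridge is cleaved, C9 reduced and C2 oxidised.
5. Stereochemistry: absolute from the 1-phenylethoxy group on the cation; C5 from the compact cycloaddition; C7 and C10 from exo-face enolate alkylations of the rigid bicycle; C6 from exo hydride then SN2 inversion; C1 from the bridge; C9 from hydride delivery directed by the C1–OH.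

Key step: step 4

Assumption: the enantiomer of 4 is taken to be the one whose 1-phenylethoxy group, by screening one face of the allyl cation, leads to 9 as drawn.

Step 1
Reactants: 1 furfuryl alcohol (furan-2-ylmethanol)
Product: 2 tert-butyl(furan-2-ylmethoxy)diphenylsilane
Conditions: TBDPSCl, imidazole, CH2Cl2, 0 °C to rt
Reagents that add atoms: tert-butyl(chloro)diphenylsilane, CC(C)(C)[Si](Cl)(c1ccccc1)c1ccccc1
Why: Silyl ether formation on the primary alcohol gives a robust protecting group that should survive the Lewis-acidic, basic, reducing and oxidising steps up to step 14; no stereocentre is formed.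

Step 2
Reactants: 3 1,1-dimethoxypropan-2-one; 4 1-phenylethanol (the enantiomer that gives (1R,2R,5S)-9 in step 4)
Product: 5 1-methoxy-1-(1-phenylethoxy)propan-2-one (both epimers at the acetal carbon)
Conditions: TsOH (1 mol%), 3 in excess, 40 °C, reduced pressure to remove MeOH
Reagents that add atoms: none
Why: Acid-catalysed transacetalisation exchanges one methoxy group for the chiral alkoxy group, excess 3 and removal of methanol favouring the mixed acetal; the acetal carbon forms as both epimers, which is immaterial because it becomes planar in step 4.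

Step 3
Reactants: 5 1-methoxy-1-(1-phenylethoxy)propan-2-one
Product: 7 triethyl{[3-methoxy-3-(1-phenylethoxy)prop-1-en-2-yl]oxy}silane, via lithium enolate 6 (not isolated)
Conditions: LiN(i-Pr)2, THF, −78 °C; then Et3SiCl, −78 °C to 0 °C
Reagents that add atoms: chlorotriethylsilane, CC[Si](Cl)(CC)CC
Why: Kinetic deprotonation at the methyl group and O-silylation (silyl enol ether formation) give the 2-silyloxyallyl acetal; no stereocentre is formed.

Step 4
Reactants: 2 tert-butyl(furan-2-ylmethoxy)diphenylsilane; 7 triethyl{[3-methoxy-3-(1-phenylethoxy)prop-1-en-2-yl]oxy}silane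
Product: 9 (1R,2R,5S)-1-[(tert-butyldiphenylsilyloxy)methyl]-2-(1-phenylethoxy)-8-oxabicyclo[3.2.1]oct-6-en-3-one (target locants: 1β,8β-oxygen bridge; 5α-alkoxy equatorial; C6 ketone; C9=C10), via silyloxyallyl cation triflate 8 (not isolated)
Conditions: 2 (1.5 equiv), TMSOTf (10 mol%), CH2Cl2, −95 °C; then Et3N, aq. NaHCO3
Reagents that add atoms: none
Why: Catalytic TMSOTf ionises the methoxy group of 7 to the planar 1-alkoxy-2-silyloxyallyl cation 8, which adds as a two-electron three-carbon unit across the 2- and 5-positions of furan 2 in a concerted but asynchronous (4+3) cycloaddition, after which the silyl group leaves the carbonyl oxygen and carries the chain by ionising the next molecule of 7. The closest known reaction type is the low-temperature (4+3) cycloaddition of furans with chiral α-alkoxy silyloxyallyl cations generated from mixed acetals. The step closes the seven-membered carbocycle (C1, C5, C6, C7, C8, C9, C10) and, with it, the oxan-4-one ring (O, C1, C5, C6, C7, C8) of the 8-oxabicyclo[3.2.1]octene, both by intermolecular cycloaddition that is suprafacial on the furan and on the allyl cation. C1 and C8 are tied cis by the furan oxygen, C5 should receive its alkoxy group equatorial (α, anti to the bridge) from the compact transition state of the W-shaped cation, and the absolute configuration is set by the 1-phenylethyl group, whose phenyl ring screens one face of the cation. The step needs regioselectivity (C5 to the substituted furan carbon, C7 to the unsubstituted one) as well as facial selectivity; the polarisation of both partners should secure it, because the unsubstituted CH2 terminus of 8, the less hindered end with the larger acceptor coefficient, bonds first to the unsubstituted and more nucleophilic α-carbon of the 2-alkylfuran, so that the alkoxy-bearing terminus closes on the substituted carbon, the orientation that heteroatom-substituted oxyallyl cations show with 2-substituted furans.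

Step 5
Reactants: 9 the bicyclic ketone of step 4; 10 tert-butyl bromoacetate
Product: 12 tert-butyl [1β,8β-epoxy-6-oxo-5α-(1-phenylethoxy)-1-(TBDPS-oxymethyl)cyclohept-9-en-7β-yl]acetate (arm axial and syn to the oxygen bridge; H-7 α), via lithium enolate 11 (not isolated)
Conditions: LiN(i-Pr)2 (1.1 equiv), THF, −78 °C; then 10, DMPU, −78 °C to −40 °C; cold aq. NH4Cl
Reagents that add atoms: none
Why: Kinetic enolate alkylation: LiN(i-Pr)2 removes the exposed axial hydrogen at C7 (the alkoxy-bearing methine C5–H beside the quaternary C1 is kinetically much less acidic) to give 11, which is alkylated on its β (exo) face because the α face is covered by the C9=C10 bridge, so the new C7 stereocentre carries the acetate arm β.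

Step 6
Reactants: 12 the 7β-acetate ketone
Product: 13 tert-butyl [1β,8β-epoxy-6α-hydroxy-5α-(1-phenylethoxy)-1-(TBDPS-oxymethyl)cyclohept-9-en-7β-yl]acetate (hydroxyl axial, anti to the bridge, trans to the C7 arm)
Conditions: LiBH(s-Bu)3, THF, −78 °C; aq. NH4Cl
Reagents that add atoms: none
Why: Ketone reduction by a bulky trialkylborohydride: hydride should reach C6 only from the β (exo) face, because the α face lies in the cavity above the C9=C10 bridge, which sets C6 with the hydroxyl α, trans to the C7 arm so that no lactone forms yet; the tert-butyl ester is inert.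

Step 7
Reactants: 13 the 6α-hydroxy ester
Product: 15 1β,8β-epoxy-5α-(1-phenylethoxy)-1-(TBDPS-oxymethyl)cyclohept-9-en-12,6β-olide (γ-lactone O6–C12(=O)–C11H2–C7; cis-fused on the β face), via C6 triflate 14 (not isolated)
Conditions: Tf2O, pyridine, CH2Cl2, −40 °C to rt
Reagents that add atoms: none
Why: Neighbouring-group lactonisation with inversion: the 6α-triflate 14 is displaced from the β face in a 5-exo SN2 attack by the carbonyl oxygen of the tert-butyl ester and the dialkoxycarbenium ion loses isobutene, so C6 is inverted to the 6β-oxygen configuration and the γ-lactone is cis-fused on the bridge face.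

Step 8
Reactants: 15 the tricyclic lactone alkene
Product: 17 1β,8β-epoxy-9β-hydroxy-5α-(1-phenylethoxy)-1-(TBDPS-oxymethyl)cycloheptane-12,6β-olide (exo alcohol; C10 is CH2), via C9 borane 16 (not isolated)
Conditions: 9-BBN, THF, 0 °C to rt; then NaBO3·4H2O, H2O, rt
Reagents that add atoms: sodium perborate, [Na+].[Na+].O[B-]1(O)OO[B-](O)(O)OO1
Why: Hydroboration–oxidation: 9-BBN adds syn to the β (exo) face of the strained alkene and should place boron on C9 and not on C10, whose exo position is nearly eclipsed with the CH2OTBDPS group on the quaternary bridgehead C1, and perborate oxidation with retention gives the 9β-alcohol, a stereocentre that is removed in step 9.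

Step 9
Reactants: 17 the 9β-alcohol
Product: 18 1β,8β-epoxy-9-oxo-5α-(1-phenylethoxy)-1-(TBDPS-oxymethyl)cycloheptane-12,6β-olide
Conditions: Dess–Martin periodinane, NaHCO3, CH2Cl2, rt
Reagents that add atoms: none
Why: Dess–Martin oxidation of the secondary alcohol gives the ketone on the two-carbon bridge, flanked by the non-enolisable bridgehead C8 and by C10H2, so no stereocentre is at risk.

Step 10
Reactants: 18 the 9-ketone
Product: 20 1β,8β-epoxy-10β-methyl-9-oxo-5α-(1-phenylethoxy)-1-(TBDPS-oxymethyl)cycloheptane-12,6β-olide (methyl exo, cis to the bridge oxygen; H-10 α), via lithium enolate 19 (not isolated)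
Conditions: LiN(SiMe3)2 (1.05 equiv), THF, −78 °C; then MeI, DMPU, −78 °C to −40 °C
Reagents that add atoms: iodomethane, CI
Why: Kinetic enolate methylation: LiN(SiMe3)2 at −78 °C should remove the exposed exo hydrogen at C10 of the ketone faster than an α-hydrogen of the lactone (C8 is a bridgehead and cannot enolise), and iodomethane attacks 19 from the β (exo) face because the α face is blocked by the three-carbon bridge and H-6, setting the C10 methyl β; the remaining C10–H is endo and shielded, so neither a second methylation nor epimerisation is expected.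

Step 11
Reactants: 20 the 10β-methyl ketone
Product: 21 1β,8β-epoxy-5α-hydroxy-10β-methyl-9-oxo-1-(TBDPS-oxymethyl)cycloheptane-12,6β-olide
Conditions: H2 (1 atm), Pd(OH)2/C, EtOAc, rt
Reagents that add atoms: none
Why: Hydrogenolysis of the benzylic C–O bond removes the chiral auxiliary as ethylbenzene and frees the 5α-hydroxyl; ketone, lactone and silyl ether are inert and no stereocentre is touched.

Step 12
Reactants: 21 the 5α-alcohol
Product: 22 1β,8β-epoxy-10β-methyl-5α-(2-methylpropanoyloxy)-9-oxo-1-(TBDPS-oxymethyl)cycloheptane-12,6β-olide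
Conditions: i-PrCOCl, pyridine, DMAP (cat.), CH2Cl2, 0 °C to rt
Reagents that add atoms: 2-methylpropanoyl chloride, CC(C)C(Cl)=O
Why: Acylation of the only free hydroxyl with the acid chloride under nucleophilic catalysis installs the 2-methylpropanoate; no stereocentre is touched.

Step 13
Reactants: 22 the 5α-isobutyrate
Product: 26 1β,8β-epoxy-10β-methyl-5α-(2-methylpropanoyloxy)-9-oxo-1-(TBDPS-oxymethyl)cyclohept-11(13)-en-12,6β-olide, via lithium lactone enolate 23 (not isolated), via Mannich base 24 (not isolated), via ammonium iodide 25 (not isolated)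
Conditions: LiN(i-Pr)2 (1.2 equiv), THF, −78 °C; Eschenmoser's salt, −78 °C to rt; then MeI, MeOH, rt; then aq. NaHCO3, EtOAc
Reagents that add atoms: N,N-dimethylmethyleneiminium iodide, C=[N+](C)C.[I-]
Why: α-Methylenation of the lactone by the Mannich route: LiN(i-Pr)2 should enolise the lactone α-CH2 selectively, since the only α-hydrogen of the ketone is the shielded endo C10–H and that of the 2-methylpropanoate is a hindered, far less acidic methine; the enolate 23 is aminomethylated by Eschenmoser's salt, and N-methylation followed by base-induced E1cB elimination of trimethylamine gives the exocyclic alkene, erasing the transient C11 stereocentre.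

Step 14
Reactants: 26 the methylene lactone silyl ether
Product: 27 1β,8β-epoxy-1-(hydroxymethyl)-10β-methyl-5α-(2-methylpropanoyloxy)-9-oxocyclohept-11(13)-en-12,6β-olide
Conditions: HF·pyridine, pyridine, THF, 0 °C to rt
Reagents that add atoms: none
Why: Fluoride-induced cleavage of the silyl ether under buffered acidic conditions frees the primary alcohol without acyl migration or conjugate addition to the methylene lactone; no stereocentre is touched.

Step 15
Reactants: 27 the primary alcohol
Product: 28 1β,8β-epoxy-1-formyl-10β-methyl-5α-(2-methylpropanoyloxy)-9-oxocyclohept-11(13)-en-12,6β-olide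
Conditions: Dess–Martin periodinane, NaHCO3, CH2Cl2, 0 °C
Reagents that add atoms: none
Why: Dess–Martin oxidation of the primary alcohol gives the aldehyde, which sits on the quaternary C1 and therefore cannot enolise or epimerise.

Step 16
Reactants: 28 the aldehyde; 29 (E)-1-bromoprop-1-ene
Product: 31 1β,8β-epoxy-1-[(E)-1-hydroxybut-2-enyl]-10β-methyl-5α-(2-methylpropanoyloxy)-9-oxocyclohept-11(13)-en-12,6β-olide (both C2 epimers), via propenylchromium dichloride 30 (not isolated)
Conditions: CrCl2 (5 equiv), NiCl2 (2 mol%), DMF, rt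
Reagents that add atoms: none
Why: Nozaki–Hiyama–Kishi reaction: the alkenylchromium reagent 30, formed from the (E)-bromide with retention of alkene geometry, should add to the aldehyde only and leave ketone, lactone, ester and acrylate untouched; C2 forms as both epimers, which is immaterial because it is oxidised in step 19.

Step 17
Reactants: 31 the bicyclic allylic alcohol
Product: 32 1β-hydroxy-1-[(E)-1-hydroxybut-2-enyl]-10β-methyl-5α-(2-methylpropanoyloxy)-9-oxocyclohept-11(13)-en-12,6β-olide (C8 now CH2; both C2 epimers)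
Conditions: SmI2 (2.2 equiv), THF–MeOH, −78 °C
Reagents that add atoms: none
Why: Reductive cleavage of an α-alkoxy ketone by SmI2: the C9 ketyl expels the adjacent C8–O bond of the strained bridge, the samarium enolate is protonated by methanol at C8, and the C1 oxygen is released as the tertiary alcohol with its configuration unchanged (the C1–O bond is not broken), which opens the temporary ring to the cycloheptanone; the fast fragmentation at −78 °C should outrun reduction of the methylene lactone.

Step 18
Reactants: 32 the β-hydroxy ketone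
Product: 33 1β,9α-dihydroxy-1-[(E)-1-hydroxybut-2-enyl]-10β-methyl-5α-(2-methylpropanoyloxy)cyclohept-11(13)-en-12,6β-olide (both C2 epimers)
Conditions: Me4NBH(OAc)3, MeCN–AcOH, −30 °C
Reagents that add atoms: none
Why: Hydroxyl-directed reduction of a β-hydroxy ketone (Evans–Saksena reduction): boron binds the 1β-hydroxyl and should deliver hydride intramolecularly through a six-membered transition state to the β face of C9, setting the C9 hydroxyl α, trans to the C1 hydroxyl; esters, lactone and alkenes are inert to the reagent.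

Step 19
Reactants: 33 the triol
Product: 34 (3aS,5R,6S,7S,8S,8aR)-7-[(2E)-but-2-enoyl]-5,7-dihydroxy-6-methyl-3-methylidene-2-oxooctahydro-2H-cyclohepta[b]furan-8-yl 2-methylpropanoate (CNP0123946.1)
Conditions: MnO2, CH2Cl2, rt
Reagents that add atoms: none
Why: Chemoselective oxidation of the allylic alcohol by MnO2 should give the (E)-enone from either C2 epimer, while the non-allylic C9 secondary and C1 tertiary alcohols remain, completing the target.

**Compound list**

1 | furfuryl alcohol | OCc1ccco1 | starting material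
2 | tert-butyl(furan-2-ylmethoxy)diphenylsilane | CC(C)(C)[Si](OCc1ccco1)(c1ccccc1)c1ccccc1 | intermediate
3 | 1,1-dimethoxypropan-2-one | COC(OC)C(C)=O | starting material
4 | 1-phenylethanol (enantiopure; the 1-phenylethyl group is drawn without its configuration throughout) | CC(O)c1ccccc1 | starting material
5 | 1-methoxy-1-(1-phenylethoxy)propan-2-one | COC(OC(C)c1ccccc1)C(C)=O | intermediate
6 | lithium 3-methoxy-3-(1-phenylethoxy)prop-1-en-2-olate | [Li]OC(=C)C(OC)OC(C)c1ccccc1 | intermediate
7 | triethyl{[3-methoxy-3-(1-phenylethoxy)prop-1-en-2-yl]oxy}silane | C=C(O[Si](CC)(CC)CC)C(OC)OC(C)c1ccccc1 | intermediate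
8 | 1-(1-phenylethoxy)-2-(triethylsilyloxy)allyl cation triflate | C=C(O[Si](CC)(CC)CC)C=[O+]C(C)c1ccccc1.[O-]S(=O)(=O)C(F)(F)F | intermediate
9 | (1R,2R,5S)-1-[(tert-butyldiphenylsilyloxy)methyl]-2-(1-phenylethoxy)-8-oxabicyclo[3.2.1]oct-6-en-3-one | O=C1C[C@H]2C=C[C@](CO[Si](c3ccccc3)(c3ccccc3)C(C)(C)C)(O2)[C@H]1OC(C)c1ccccc1 | intermediate
10 | tert-butyl bromoacetate | CC(C)(C)OC(=O)CBr | starting material
11 | lithium enolate of 9 (C6–OLi, C6=C7) | [Li]OC1=C[C@H]2C=C[C@](CO[Si](c3ccccc3)(c3ccccc3)C(C)(C)C)(O2)[C@H]1OC(C)c1ccccc1 | intermediate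
12 | 7β-(tert-butoxycarbonylmethyl) ketone | O=C1[C@H](CC(=O)OC(C)(C)C)[C@H]2C=C[C@](CO[Si](c3ccccc3)(c3ccccc3)C(C)(C)C)(O2)[C@H]1OC(C)c1ccccc1 | intermediate
13 | 6α-hydroxy 7β-acetate ester | O[C@H]1[C@H](CC(=O)OC(C)(C)C)[C@H]2C=C[C@](CO[Si](c3ccccc3)(c3ccccc3)C(C)(C)C)(O2)[C@H]1OC(C)c1ccccc1 | intermediate
14 | 6α-trifluoromethanesulfonate of 13 | O=S(=O)(O[C@H]1[C@H](CC(=O)OC(C)(C)C)[C@H]2C=C[C@](CO[Si](c3ccccc3)(c3ccccc3)C(C)(C)C)(O2)[C@H]1OC(C)c1ccccc1)C(F)(F)F | intermediate
15 | cis-fused 12,6β-lactone with C9=C10 | C1C(=O)O[C@@H]2[C@H]1[C@H]3C=C[C@](CO[Si](c4ccccc4)(c4ccccc4)C(C)(C)C)(O3)[C@H]2OC(C)c1ccccc1 | intermediate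
16 | 9β-(9-borabicyclo[3.3.1]nonan-9-yl) lactone | C1C(=O)O[C@@H]2[C@H]1[C@H]3[C@H](B4C5CCCC4CCC5)C[C@](CO[Si](c4ccccc4)(c4ccccc4)C(C)(C)C)(O3)[C@H]2OC(C)c1ccccc1 | intermediate
17 | 9β-hydroxy lactone | C1C(=O)O[C@@H]2[C@H]1[C@H]3[C@H](O)C[C@](CO[Si](c4ccccc4)(c4ccccc4)C(C)(C)C)(O3)[C@H]2OC(C)c1ccccc1 | intermediate
18 | 9-oxo lactone | C1C(=O)O[C@@H]2[C@H]1[C@H]3C(=O)C[C@](CO[Si](c4ccccc4)(c4ccccc4)C(C)(C)C)(O3)[C@H]2OC(C)c1ccccc1 | intermediate
19 | lithium enolate of 18 (C9–OLi, C9=C10) | C1C(=O)O[C@@H]2[C@H]1[C@H]3C(O[Li])=C[C@](CO[Si](c4ccccc4)(c4ccccc4)C(C)(C)C)(O3)[C@H]2OC(C)c1ccccc1 | intermediate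
20 | 10β-methyl-9-oxo lactone | C1C(=O)O[C@@H]2[C@H]1[C@H]3C(=O)[C@H](C)[C@](CO[Si](c4ccccc4)(c4ccccc4)C(C)(C)C)(O3)[C@H]2OC(C)c1ccccc1 | intermediate
21 | 5α-hydroxy-10β-methyl-9-oxo lactone | C1C(=O)O[C@@H]2[C@H]1[C@H]3C(=O)[C@H](C)[C@](CO[Si](c4ccccc4)(c4ccccc4)C(C)(C)C)(O3)[C@H]2O | intermediate
22 | 5α-(2-methylpropanoyloxy)-10β-methyl-9-oxo lactone | C1C(=O)O[C@@H]2[C@H]1[C@H]3C(=O)[C@H](C)[C@](CO[Si](c4ccccc4)(c4ccccc4)C(C)(C)C)(O3)[C@H]2OC(=O)C(C)C | intermediate
23 | lithium lactone enolate of 22 | C1=C(O[Li])O[C@@H]2[C@H]1[C@H]3C(=O)[C@H](C)[C@](CO[Si](c4ccccc4)(c4ccccc4)C(C)(C)C)(O3)[C@H]2OC(=O)C(C)C | intermediate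
24 | 11-(dimethylaminomethyl) lactone (C11 epimers) | CN(C)CC1C(=O)O[C@@H]2[C@H]1[C@H]3C(=O)[C@H](C)[C@](CO[Si](c4ccccc4)(c4ccccc4)C(C)(C)C)(O3)[C@H]2OC(=O)C(C)C | intermediate
25 | 11-(trimethylammoniomethyl) lactone iodide | C[N+](C)(C)CC1C(=O)O[C@@H]2[C@H]1[C@H]3C(=O)[C@H](C)[C@](CO[Si](c4ccccc4)(c4ccccc4)C(C)(C)C)(O3)[C@H]2OC(=O)C(C)C.[I-] | intermediate
26 | bicyclic 11(13)-methylene lactone silyl ether | C=C1C(=O)O[C@@H]2[C@H]1[C@H]3C(=O)[C@H](C)[C@](CO[Si](c4ccccc4)(c4ccccc4)C(C)(C)C)(O3)[C@H]2OC(=O)C(C)C | intermediate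
27 | bicyclic primary alcohol | C=C1C(=O)O[C@@H]2[C@H]1[C@H]3C(=O)[C@H](C)[C@](CO)(O3)[C@H]2OC(=O)C(C)C | intermediate
28 | bicyclic aldehyde | C=C1C(=O)O[C@@H]2[C@H]1[C@H]3C(=O)[C@H](C)[C@](C=O)(O3)[C@H]2OC(=O)C(C)C | intermediate
29 | (E)-1-bromoprop-1-ene | C/C=C/Br | starting material
30 | (E)-prop-1-enylchromium dichloride | C/C=C/[Cr](Cl)Cl | intermediate
31 | bicyclic (E)-allylic alcohol (C2 epimers) | C=C1C(=O)O[C@@H]2[C@H]1[C@H]3C(=O)[C@H](C)[C@](C(O)/C=C/C)(O3)[C@H]2OC(=O)C(C)C | intermediate
32 | ring-opened 1β-hydroxy-9-ketone (C2 epimers) | C=C1C(=O)O[C@@H]2[C@H]1CC(=O)[C@H](C)[C@@](O)(C(O)/C=C/C)[C@H]2OC(=O)C(C)C | intermediate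
33 | 1β,9α-diol allylic alcohol (C2 epimers) | C=C1C(=O)O[C@@H]2[C@H]1C[C@@H](O)[C@H](C)[C@@](O)(C(O)/C=C/C)[C@H]2OC(=O)C(C)C | intermediate
34 | CNP0123946.1 | C=C1C(=O)O[C@@H]2[C@H]1C[C@@H](O)[C@H](C)[C@@](O)(C(=O)/C=C/C)[C@H]2OC(=O)C(C)C | target

**Count and risks**

Total steps: 19. Longest linear sequence: 18 steps (steps 2 and 3, then 4 to 19, from 3 and 4).

Step 4. After the first C–C bond forms, closure at the hindered substituted furan carbon may lose out to desilylation (electrophilic substitution of the furan in place of cycloaddition), and regio- or facial selectivity may erode with the 2-substituted furan. The fallback sets out from the appropriate enantiomer of 4 and generates the oxyallyl species without a silyl Lewis acid. Addition of 4 to epichlorohydrin (BF3·OEt2 cat., 0 °C) should give 1-chloro-3-(1-phenylethoxy)propan-2-ol F1. Dess–Martin oxidation should give 1-chloro-3-(1-phenylethoxy)propan-2-one F2. With furan 2 and sodium 2,2,2-trifluoroethoxide in 2,2,2-trifluoroethanol, F2 forms the free alkoxy-oxyallyl zwitterion, whose (4+3) cycloaddition returns to the route at 9.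

Step 10. Competing deprotonation of the lactone, or proton transfer from it to the ketone enolate, would lead to methylation at C11 (loss of chemoselectivity). The fallback sets out from 17 and blocks the lactone α-position before the ketone exists. LiN(i-Pr)2 (2.2 equiv) then Eschenmoser's salt should give the 11-(dimethylaminomethyl) derivative of 17 F7. Swern oxidation gives the amino ketone F8. LiN(SiMe3)2 and MeI at −78 °C, quenched cold with aqueous ammonia, should give the 10β-methyl amino ketone F9. Hydrogenolysis (H2, Pd(OH)2/C, EtOAc–AcOH) gives the 5α-alcohol F10. Acylation with i-PrCOCl and pyridine comes back to the route at 24, which is taken through the MeI and NaHCO3 stages of step 13 to 26.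

Step 8. Boron may add to C10 as well as C9 (poor regioselectivity of hydroboration). The fallback sets out from 15 and fixes the regiochemistry by differentiating a diol. OsO4 (cat.) with N-methylmorpholine N-oxide should give the exo 9β,10β-diol F3. Et3SiCl and imidazole silylate the less hindered 9-hydroxyl to the 9β-triethylsilyl ether F4. PhOC(S)Cl and DMAP give the 10β-O-phenoxythiocarbonyl derivative F5. Barton–McCombie deoxygenation (Bu3SnH, AIBN, toluene, 80 °C) gives the 9β-triethylsilyl ether of 17 F6. PPTS in MeOH comes back to the route at 17.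

**Further compounds**

F1 | step 4 | 1-chloro-3-(1-phenylethoxy)propan-2-ol (carbinol epimers) | OC(CCl)COC(C)c1ccccc1
F2 | step 4 | 1-chloro-3-(1-phenylethoxy)propan-2-one | O=C(CCl)COC(C)c1ccccc1
F3 | step 8 | 9β,10β-dihydroxy derivative of 15 | C1C(=O)O[C@@H]2[C@H]1[C@H]3[C@H](O)[C@H](O)[C@](CO[Si](c4ccccc4)(c4ccccc4)C(C)(C)C)(O3)[C@H]2OC(C)c1ccccc1
F4 | step 8 | 9β-triethylsilyl ether of F3 | C1C(=O)O[C@@H]2[C@H]1[C@H]3[C@H](O[Si](CC)(CC)CC)[C@H](O)[C@](CO[Si](c4ccccc4)(c4ccccc4)C(C)(C)C)(O3)[C@H]2OC(C)c1ccccc1
F5 | step 8 | 10β-O-(phenoxythiocarbonyl) derivative of F4 | C1C(=O)O[C@@H]2[C@H]1[C@H]3[C@H](O[Si](CC)(CC)CC)[C@H](OC(=S)Oc4ccccc4)[C@](CO[Si](c4ccccc4)(c4ccccc4)C(C)(C)C)(O3)[C@H]2OC(C)c1ccccc1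
F6 | step 8 | 9β-triethylsilyl ether of 17 | C1C(=O)O[C@@H]2[C@H]1[C@H]3[C@H](O[Si](CC)(CC)CC)C[C@](CO[Si](c4ccccc4)(c4ccccc4)C(C)(C)C)(O3)[C@H]2OC(C)c1ccccc1
F7 | step 10 | 11-(dimethylaminomethyl) derivative of 17 (C11 epimers) | CN(C)CC1C(=O)O[C@@H]2[C@H]1[C@H]3[C@H](O)C[C@](CO[Si](c4ccccc4)(c4ccccc4)C(C)(C)C)(O3)[C@H]2OC(C)c1ccccc1
F8 | step 10 | 11-(dimethylaminomethyl) derivative of 18 | CN(C)CC1C(=O)O[C@@H]2[C@H]1[C@H]3C(=O)C[C@](CO[Si](c4ccccc4)(c4ccccc4)C(C)(C)C)(O3)[C@H]2OC(C)c1ccccc1
F9 | step 10 | 11-(dimethylaminomethyl) derivative of 20 | CN(C)CC1C(=O)O[C@@H]2[C@H]1[C@H]3C(=O)[C@H](C)[C@](CO[Si](c4ccccc4)(c4ccccc4)C(C)(C)C)(O3)[C@H]2OC(C)c1ccccc1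
F10 | step 10 | 11-(dimethylaminomethyl) derivative of 21 | CN(C)CC1C(=O)O[C@@H]2[C@H]1[C@H]3C(=O)[C@H](C)[C@](CO[Si](c4ccccc4)(c4ccccc4)C(C)(C)C)(O3)[C@H]2O
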